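(All runs come from a simulation from invented constants, and the scatter is random.)

Two questions stand on this flask, and both look at one moment: when 30 % of the two substrates together are converted.

- apparent order in partner when 30 % of the left-handed substrate and right-handed substrate together are converted (percent change of the rate of making left-handed product for one percent more partner charged)
- factor on the rate of making left-handed product when 30 % of the left-handed substrate and right-handed substrate together are converted if free catalyst is charged twice over

| setting | larch | maple | flask |
|---|---|---|---|
| left-handed substrate | 0.50 M | 0.50 M | 0.50 M |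
| right-handed substrate | 0.50 M | 0.50 M | 0.50 M |
| partner | 1.4 M | 2.2 M | 1.00 M |
| free catalyst | 2.5 mM | 2.5 mM | 2.5 mM |
| impurity | 2 mM | 2 mM | 2.0 mM |
| remark | run made earlier | run made earlier |  |

| run | time / h | left-handed product / % | left-handed substrate / % |
|---|---|---|---|
| larch | 1.00 | 5.8 | 45.0 |
| larch | 1.33 | 6.2 | 42.3 |
| larch | 2.00 | 9.0 | 41.4 |
| larch | 3.00 | 14.1 | 37.3 |
| larch | 5.00 | 15.4 | 32.6 |
| larch | 8.00 | 19.6 | 30.2 |
| larch | 12.0 | 24.8 | 25.7 |
| maple | 0.667 | 4.4 | 43.7 |
| maple | 2.00 | 12.0 | 37.5 |
| maple | 3.00 | 14.7 | 35.9 |
| maple | 5.00 | 19.5 | 28.4 |
| maple | 8.00 | 26.9 | 24.3 |
| maple | 10.0 | 30.5 | 19.0 |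
| maple | 12.0 | 32.4 | 17.4 |

(scatter of a reading: 1 percentage point)

- free catalyst is single-handed; left-handed substrate and right-handed substrate are mirror images of each other, charged as a racemate, each of them at the stated concentration
- the earlier runs were read with a standard deviation of 1 percentage point
- no earlier run changes the charge of free catalyst; that part of a forecast is a guess

We draw the curve of left-handed product from the earlier runs. It starts steeply: larch makes 5.8 % in its first 1.00 h. It then bends, for between 5.00 h and 8.00 h larch gains 4.2 percentage points, so the knee lies before 5.00 h. The last slope read over the first is 0.224 in larch and 0.208 in maple, rough readings, since substrate and partner have fallen too.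

Impurity is charged below catalyst, so if each impurity removes one catalyst for good, impurity is the limiting reagent of that loss. We call the share of catalyst left over afterwards the surviving share, which is 0.200 in larch, maple and this flask alike, and it lies near both readings.

Larch stands at 24.8 % product at 12.0 h, and this flask has less partner, so we expect its look later than that, past the knee. Our rate there follows catalyst above impurity, and charging catalyst twice over multiplies that excess by 6.00, a guess, as no run varies the charge.

From 5.00 h to 12.0 h maple gains 1.37 times what larch gains, against a charge ratio of 1.57, so we roughly take first order in partner. With one partner per substrate converted, 0.700 M remains at the look, which gives an order of 1.43.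

The forecast gave an order of 1.2 and a factor of 2.5, both lower than ours, and said of the factor that the impurity “could push it well higher”.

The flask gives an order of 1.4 and a factor of 5.86.

    free catalyst + left-handed substrate ⇌ catalyst intermediate A (K = 11.0 M⁻¹, k = 530 M⁻¹ h⁻¹)
    free catalyst + right-handed substrate ⇌ catalyst intermediate B (K = 0.550 M⁻¹, k = 150 M⁻¹ h⁻¹)
    partner + catalyst intermediate A → free catalyst + left-handed product (k = 25.0 M⁻¹ h⁻¹)
    partner + catalyst intermediate B → free catalyst + right-handed product (k = 8.30 M⁻¹ h⁻¹)
    free catalyst + impurity → spent catalyst (k = 880 M⁻¹ h⁻¹)

In this flask impurity takes free catalyst at 1.8 h⁻¹ per free catalyst with impurity as charged, and impurity is down to 4.42 % of its charge at 15.0 h, earlier than the look at 26.4 h. At 150 h impurity stands at 0 %, and spent catalyst, against the 80.0 % that the surviving share leaves for it, stands at 80.0 %.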